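**Retrosynthetic overview**
1. Target ⇒ aldehyde 15 + silylpropyne 16: Z-selective Peterson enyne synthesis and C–Si cleavage, last step.
2. E-bromoalkene ⇒ Z-alkenylboronate 13 (stereoretentive bromodeboronation) ⇒ allyl compound 9 + boronate 12 (cross-metathesis).
3. Ring C–Br ⇒ alcohol 8 (Appel, inversion); ring C–Cl and C–OH ⇒ enone 6 (conjugate hydrochlorination, then ketone reduction).
4. Enone 6 ⇒ furyl carbinol 3 + ketene silyl acetal 4: one-flask Achmatowicz dearomatisation and C-glycosylation. This is the only ring-forming event (furan → oxane).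
5. Carbinol 3 ⇒ furfural + allylboronate 2 (catalytic asymmetric allylboration).

Assumption: the SMILES is taken literally, i.e. (2R,3S,5S,6R) with the two side chains trans across the ring oxygen and each halogen trans to its neighbouring chain; the catalyst (R)-TRIP and reagents 2, 4 and 16 are bought.

**Route**

Step 1
Reactants: 1 furfural; 2 allylboronic acid pinacol ester
Product: 3 (1R)-1-(furan-2-yl)but-3-en-1-ol
Conditions: (R)-3,3'-bis(2,4,6-triisopropylphenyl)-1,1'-binaphthyl-2,2'-diyl hydrogen phosphate [(R)-TRIP, 5 mol %], toluene, −30 °C; aq. NaHCO3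
Reagents that add atoms: allylboronic acid pinacol ester 2, C=CCB1OC(C)(C)C(C)(C)O1
Why: Chiral phosphoric acid catalysed allylboration through a chair transition state with the acid hydrogen-bonded to a boronate oxygen; the (R)-acid gives the R carbinol (the sense known for aryl aldehydes), which becomes the ring carbon that carries the bromopentenyl chain.

Step 2
Reactants: 3 (1R)-1-(furan-2-yl)but-3-en-1-ol; 4 tert-butyl[(1-methoxyethenyl)oxy]dimethylsilane
Product: 6 methyl 2-[(2R,6R)-5-oxo-6-(prop-2-en-1-yl)-5,6-dihydro-2H-pyran-2-yl]acetate, via lactol 5 (not isolated)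
Conditions: mCPBA (1.05 equiv), CH2Cl2, 0 °C; then 4 (4 equiv), 0 °C; BF3·OEt2 (2.5 equiv), −78 → −40 °C
Reagents that add atoms: 3-chloroperoxybenzoic acid (mCPBA), OOC(=O)c1cccc(Cl)c1; ketene silyl acetal 4, COC(=C)O[Si](C)(C)C(C)(C)C
Why: Proposed new method: the Achmatowicz oxidative ring expansion of a furyl carbinol and the Lewis acid C-glycosylation of the derived pyranone with a silyl enol ether (Mukaiyama type) are both known and are joined here in one flask; the peracid opens the furan to an ene-dione that closes to lactol 5, excess 4 silylates the benzoic acid by-product, BF3 ionises the anomeric C–O bond, and 4 attacks the oxocarbenium ion on the face opposite the allyl group, which sets the 2,6-trans ring.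

Step 3
Reactants: 6 methyl 2-[(2R,6R)-5-oxo-6-(prop-2-en-1-yl)-5,6-dihydro-2H-pyran-2-yl]acetate
Product: 8 methyl 2-[(2R,3S,5R,6R)-3-chloro-5-hydroxy-6-(prop-2-en-1-yl)oxan-2-yl]acetate, via chloroketone 7 (not isolated)
Conditions: HCl (4 M in dioxane, 3 equiv), CH2Cl2, −30 °C; then MeOH, CeCl3·7H2O, NaBH4, −78 °C
Reagents that add atoms: hydrogen chloride, Cl
Why: Conjugate hydrochlorination of the enone (chloride adds axially to the β-carbon, anti to the neighbouring CH2CO2Me group) followed by Luche reduction in the same flask; hydride enters the ketone from the face opposite both the new C–Cl bond and the allyl group, so the alcohol ends cis to both, and the labile β-chloro ketone is never isolated.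

Step 4
Reactants: 8 methyl 2-[(2R,3S,5R,6R)-3-chloro-5-hydroxy-6-(prop-2-en-1-yl)oxan-2-yl]acetate
Product: 9 methyl 2-[(2R,3S,5S,6R)-5-bromo-3-chloro-6-(prop-2-en-1-yl)oxan-2-yl]acetate
Conditions: CBr4, P(n-C8H17)3, toluene, 70 °C
Reagents that add atoms: carbon tetrabromide, BrC(Br)(Br)Br
Why: Appel reaction; bromide displaces the alkoxyphosphonium ion by SN2 with inversion, which puts bromine trans to the allyl group and trans to chlorine.

Step 5
Reactants: 10 2-bromobut-1-ene
Product: 12 2-(but-1-en-2-yl)-4,4,5,5-tetramethyl-1,3,2-dioxaborolane, via Grignard reagent 11 (not isolated)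
Conditions: Mg, THF, 40 °C; then i-PrOB(pin), −78 °C → rt; aq. NH4Cl
Reagents that add atoms: 2-isopropoxy-4,4,5,5-tetramethyl-1,3,2-dioxaborolane, CC(C)OB1OC(C)(C)C(C)(C)O1; magnesium, [Mg] (in 11 only)
Why: Magnesium insertion into the alkenyl bromide and electrophilic borylation of the Grignard reagent with a borate ester; no stereocentre is formed.

Step 6
Reactants: 9 methyl 2-[(2R,3S,5S,6R)-5-bromo-3-chloro-6-(prop-2-en-1-yl)oxan-2-yl]acetate; 12 2-(but-1-en-2-yl)-4,4,5,5-tetramethyl-1,3,2-dioxaborolane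
Product: 13 methyl 2-[(2R,3S,5S,6R)-5-bromo-3-chloro-6-[(2Z)-3-(4,4,5,5-tetramethyl-1,3,2-dioxaborolan-2-yl)pent-2-en-1-yl]oxan-2-yl]acetate
Conditions: second-generation Grubbs catalyst RuCl2(=CHPh)(PCy3)(H2IMes) (10 mol %), 12 (4 equiv), CH2Cl2, 40 °C
Reagents that add atoms: boronate 12, C=C(CC)B1OC(C)(C)C(C)(C)O1
Why: Olefin cross-metathesis of a terminal alkene with a 1,1-disubstituted alkenylboronate, with loss of ethene; the ring CH2 avoids the bulky pinacolboryl group in the ruthenacyclobutane, so boron ends trans to the ring CH2 (Z), the sense known for 1-alkylvinyl pinacol boronates.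

Step 7
Reactants: 13 methyl 2-[(2R,3S,5S,6R)-5-bromo-3-chloro-6-[(2Z)-3-(4,4,5,5-tetramethyl-1,3,2-dioxaborolan-2-yl)pent-2-en-1-yl]oxan-2-yl]acetate
Product: 14 methyl 2-[(2R,3S,5S,6R)-5-bromo-6-[(2E)-3-bromopent-2-en-1-yl]-3-chlorooxan-2-yl]acetate
Conditions: CuBr2 (3 equiv), MeOH/H2O 1:1, 60 °C
Reagents that add atoms: copper dibromide, Br[Cu]Br
Why: Copper-mediated bromodeboronation (boron-to-copper transmetalation, then C–Br bond formation at the same carbon) proceeds with retention, so bromine takes the place of boron and the E bromoalkene results; no other alkene is present at this stage.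

Step 8
Reactants: 14 methyl 2-[(2R,3S,5S,6R)-5-bromo-6-[(2E)-3-bromopent-2-en-1-yl]-3-chlorooxan-2-yl]acetate
Product: 15 2-[(2R,3S,5S,6R)-5-bromo-6-[(2E)-3-bromopent-2-en-1-yl]-3-chlorooxan-2-yl]acetaldehyde
Conditions: i-Bu2AlH (1.1 equiv), CH2Cl2, −78 °C; MeOH, then aq. KNaC4H4O6
Reagents that add atoms: none
Why: Partial ester reduction; the tetrahedral aluminium hemiacetal is stable at −78 °C and gives the aldehyde on work-up, with no stereocentre touched.

Step 9
Reactants: 15 2-[(2R,3S,5S,6R)-5-bromo-6-[(2E)-3-bromopent-2-en-1-yl]-3-chlorooxan-2-yl]acetaldehyde; 16 1,3-bis(triisopropylsilyl)propyne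
Product: 19 (2R,3S,5S,6R)-3-bromo-2-[(2E)-3-bromopent-2-en-1-yl]-5-chloro-6-[(2Z)-pent-2-en-4-yn-1-yl]oxane, via lithiated propyne 17 (not isolated), via silyl enyne 18 (not isolated)
Conditions: 16, n-BuLi, THF, −20 °C; 15, −78 → 0 °C; then n-Bu4NF, THF, 0 °C
Reagents that add atoms: 1,3-bis(triisopropylsilyl)propyne 16, CC(C)[Si](C(C)C)(C(C)C)CC#C[Si](C(C)C)(C(C)C)C(C)C; butyllithium, [Li]CCCC (lithium in 17 only)
Why: Peterson olefination with the lithiated 1,3-disilylpropyne gives the Z enyne by syn elimination of the kinetically formed β-silyl alkoxide (Z:E about 20:1), and fluoride then cleaves the alkynyl C–Si bond in the same flask.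

**Compound list**
1 | furfural (furan-2-carbaldehyde) | O=Cc1ccco1 | starting material
2 | allylboronic acid pinacol ester | C=CCB1OC(C)(C)C(C)(C)O1 | starting material
3 | (1R)-1-(furan-2-yl)but-3-en-1-ol | C=CC[C@@H](O)c1ccco1 | intermediate
4 | tert-butyl[(1-methoxyethenyl)oxy]dimethylsilane | COC(=C)O[Si](C)(C)C(C)(C)C | starting material
5 | (2R)-6-hydroxy-2-(prop-2-en-1-yl)-2H-pyran-3(6H)-one (both C6 epimers) | OC1O[C@H](CC=C)C(=O)C=C1 | intermediate (not isolated)
6 | methyl 2-[(2R,6R)-5-oxo-6-(prop-2-en-1-yl)-5,6-dihydro-2H-pyran-2-yl]acetate | COC(=O)C[C@H]1O[C@H](CC=C)C(=O)C=C1 | intermediate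
7 | methyl 2-[(2R,3S,6R)-3-chloro-5-oxo-6-(prop-2-en-1-yl)oxan-2-yl]acetate | COC(=O)C[C@H]1O[C@H](CC=C)C(=O)C[C@@H]1Cl | intermediate (not isolated)
8 | methyl 2-[(2R,3S,5R,6R)-3-chloro-5-hydroxy-6-(prop-2-en-1-yl)oxan-2-yl]acetate | COC(=O)C[C@H]1O[C@H](CC=C)[C@H](O)C[C@@H]1Cl | intermediate
9 | methyl 2-[(2R,3S,5S,6R)-5-bromo-3-chloro-6-(prop-2-en-1-yl)oxan-2-yl]acetate | COC(=O)C[C@H]1O[C@H](CC=C)[C@@H](Br)C[C@@H]1Cl | intermediate
10 | 2-bromobut-1-ene | C=C(Br)CC | starting material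
11 | but-1-en-2-ylmagnesium bromide | CCC(=C)[Mg]Br | intermediate (not isolated)
12 | 2-(but-1-en-2-yl)-4,4,5,5-tetramethyl-1,3,2-dioxaborolane | C=C(CC)B1OC(C)(C)C(C)(C)O1 | intermediate
13 | methyl 2-[(2R,3S,5S,6R)-5-bromo-3-chloro-6-[(2Z)-3-(4,4,5,5-tetramethyl-1,3,2-dioxaborolan-2-yl)pent-2-en-1-yl]oxan-2-yl]acetate | COC(=O)C[C@H]1O[C@H](C/C=C(/B2OC(C)(C)C(C)(C)O2)CC)[C@@H](Br)C[C@@H]1Cl | intermediate
14 | methyl 2-[(2R,3S,5S,6R)-5-bromo-6-[(2E)-3-bromopent-2-en-1-yl]-3-chlorooxan-2-yl]acetate | COC(=O)C[C@H]1O[C@H](C/C=C(/Br)CC)[C@@H](Br)C[C@@H]1Cl | intermediate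
15 | 2-[(2R,3S,5S,6R)-5-bromo-6-[(2E)-3-bromopent-2-en-1-yl]-3-chlorooxan-2-yl]acetaldehyde | O=CC[C@H]1O[C@H](C/C=C(/Br)CC)[C@@H](Br)C[C@@H]1Cl | intermediate
16 | 1,3-bis(triisopropylsilyl)propyne | CC(C)[Si](C(C)C)(C(C)C)CC#C[Si](C(C)C)(C(C)C)C(C)C | starting material
17 | [1,3-bis(triisopropylsilyl)prop-2-yn-1-yl]lithium | [Li]C(C#C[Si](C(C)C)(C(C)C)C(C)C)[Si](C(C)C)(C(C)C)C(C)C | intermediate (not isolated)
18 | [(3Z)-5-[(2R,3S,5S,6R)-5-bromo-6-[(2E)-3-bromopent-2-en-1-yl]-3-chlorooxan-2-yl]pent-3-en-1-yn-1-yl]tri(propan-2-yl)silane | CC(C)[Si](C(C)C)(C(C)C)C#C/C=C\C[C@H]1O[C@H](C/C=C(/Br)CC)[C@@H](Br)C[C@@H]1Cl | intermediate (not isolated)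
19 | (2R,3S,5S,6R)-3-bromo-2-[(2E)-3-bromopent-2-en-1-yl]-5-chloro-6-[(2Z)-pent-2-en-4-yn-1-yl]oxane | C#C/C=C\C[C@H]1O[C@H](C/C=C(/Br)CC)[C@@H](Br)C[C@@H]1Cl | target

**Step count**
Total: 9 steps. Longest linear sequence: 8 steps (steps 1–4 and 6–9); step 5 is a one-step side branch.

**Three steps most likely to fail**

Step 2 (one-flask dearomatisation and C-glycosylation). The free lactol and the benzoic acid may consume the ketene acetal, the acetal may add to the enone in a Michael sense, or the trans selectivity may drop. The fallback sets out from 3 and comes back at 6. The Achmatowicz reaction is run on its own (NBS, NaHCO3, NaOAc, THF/H2O, 0 °C) and lactol 5 is isolated. It is acetylated (Ac2O, pyridine, DMAP) to the anomeric acetate (6R)-5-oxo-6-(prop-2-en-1-yl)-5,6-dihydro-2H-pyran-2-yl acetate F1. This stable donor is then coupled with 4 under Me3SiOTf in CH2Cl2 at −78 °C to give 6.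

Step 3 (hydrochlorination and reduction). The β-chloro ketone can lose HCl or epimerise next to the ketone, and the hydride may enter from the other face. The fallback sets out from 7 and comes back at 8. Ketone 7 is reduced without facial demands (NaBH4, MeOH/CH2Cl2, −40 °C), and the C5-epimeric alcohol methyl 2-[(2R,3S,5S,6R)-3-chloro-5-hydroxy-6-(prop-2-en-1-yl)oxan-2-yl]acetate F2 is separated. It is inverted by Mitsunobu esterification (4-nitrobenzoic acid, PPh3, DIAD, toluene) to the 4-nitrobenzoate (2R,3R,5S,6R)-5-chloro-6-(2-methoxy-2-oxoethyl)-2-(prop-2-en-1-yl)oxan-3-yl 4-nitrobenzoate F3. Methanolysis (K2CO3, MeOH, 0 °C) then gives 8.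

Step 6 (cross-metathesis to a trisubstituted alkenylboronate). Turnover may be slow, 9 may homodimerise, and Z selectivity may be incomplete with an ethyl group. The fallback sets out from 9 and comes back at 13. Ozonolysis (O3, CH2Cl2, −78 °C; PPh3) gives the aldehyde methyl 2-[(2R,3S,5S,6R)-5-bromo-3-chloro-6-(2-oxoethyl)oxan-2-yl]acetate F4. The reagent 1,1-bis(4,4,5,5-tetramethyl-1,3,2-dioxaborolan-2-yl)propane F5 is made from bis(pinacolboryl)methane, lithium 2,2,6,6-tetramethylpiperidide (LiNC9H18) and EtI in THF. F5 is deprotonated with the same base at 0 °C and added to F4 at −78 °C (boron-Wittig olefination), which gives 13 with the chain again trans to boron.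

**Further compounds**
F1 | step 2 | (6R)-5-oxo-6-(prop-2-en-1-yl)-5,6-dihydro-2H-pyran-2-yl acetate (both anomers) | CC(=O)OC1O[C@H](CC=C)C(=O)C=C1
F2 | step 3 | methyl 2-[(2R,3S,5S,6R)-3-chloro-5-hydroxy-6-(prop-2-en-1-yl)oxan-2-yl]acetate | COC(=O)C[C@H]1O[C@H](CC=C)[C@@H](O)C[C@@H]1Cl
F3 | step 3 | (2R,3R,5S,6R)-5-chloro-6-(2-methoxy-2-oxoethyl)-2-(prop-2-en-1-yl)oxan-3-yl 4-nitrobenzoate | COC(=O)C[C@H]1O[C@H](CC=C)[C@H](OC(=O)c2ccc(cc2)[N+](=O)[O-])C[C@@H]1Cl
F4 | step 6 | methyl 2-[(2R,3S,5S,6R)-5-bromo-3-chloro-6-(2-oxoethyl)oxan-2-yl]acetate | COC(=O)C[C@H]1O[C@H](CC=O)[C@@H](Br)C[C@@H]1Cl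
F5 | step 6 | 1,1-bis(4,4,5,5-tetramethyl-1,3,2-dioxaborolan-2-yl)propane | CCC(B1OC(C)(C)C(C)(C)O1)B1OC(C)(C)C(C)(C)O1
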